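A percent of charge is the unit here, and in this flask, the amber run followed onward, a percent of starting material equals a percent of protic impurity, since the two charges match.

- amber: starting material 20 mM; gas phase 4.4 mM (held); protic impurity 20 mM; the very flask that is asked about, followed so far
- flask: starting material 20 mM; gas phase 4.4 mM (held); protic impurity 20.0 mM; time 3.0 min

amber run (percent of the starting material charged)

| time / s | target / % | starting material / % |
|---|---|---|
| 10.0 | 3.5 | 86.4 |
| 15.0 | 5.8 | 79.9 |
| 25.0 | 10.2 | 68.0 |
| 30.0 | 12.6 | 63.0 |
| 40.0 | 15.8 | 54.3 |
| 50.0 | 19.5 | 46.2 |

(each reading ± 0.3 percentage points)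

- the earlier runs were read with a standard deviation of 0.3 percentage points
- at the start none of the gas phase is in solution

- the target standing at 3.0 min, as a percentage of the starting material charged
- concentration of dissolved gas in solution at 3.0 min, in percent of saturation

My own reckoning assumes that starting material not found as target was lost to impurity, one for one. So h, the fraction of impurity left, is starting material left plus target: 65.7% at 50.0 s. That reading gives 0.464 for the selectivity factor σ, the target divided by ln(1/h). If target needs starting material and dissolved gas, and quenching needs starting material and impurity, then c(starting material) cancels from σ, and so does the impurity charge, while c(dissolved gas) holds. But the gas starts undissolved, and σ reads 0.329 at 10.0 s, lower, so the last reading serves. Extended first order, the reckoning puts a, the starting material left in this flask, at 6.20% at 3.0 min. Solving h = a + σ ln(1/h) then gives an estimated h of 44.0% and an estimated target of 38.1%.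

The forecast differs: target 40% (range 35% to 45%), “taking selectivity as about 0.49 and then 0.53 over the remaining conversion, gives about 40%”, and saturation 97% (range 91% to 99.7%).

At 3.00 min the flask gives 34.5% target and 93.5% of saturation, and it also holds 5.74% over-reacted product.

    starting material + protic impurity → quenched substrate (k = 0.578 M⁻¹ s⁻¹)
    dissolved gas ⇌ dormant form (K = 5.90, k = 0.00572 s⁻¹)
    starting material → decomposition product (k = 7.04 × 10⁻⁶ s⁻¹)
    gas phase ⇌ dissolved gas, rate k4*(csat - [dissolved gas]) (kL = 0.150 s⁻¹)
    starting material + dissolved gas → target (k = 1.84 M⁻¹ s⁻¹)
    dissolved gas + target → over-reacted product (k = 0.332 M⁻¹ s⁻¹)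

With 48% of the impurity left in this flask at 3.00 min, σ gives 34.1%. The neighbouring flask is charged with 34 mM of impurity, 1.70 equiv, and keeps 59% of its own charge at 3.00 min, so the same σ gives 24.5%. Its target stands at 23.7%.

The data were computed for substances that don't exist.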